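**Retrosynthetic overview**
- The target comes from BCl3 cleavage of two isopropyl ethers on a 1,3-dimethyl-3,4-dihydroisoquinoline, whose C=N ring closes by condensation of an amino ketone made from an N-Boc lactam and MeMgBr.
- The biaryl bond comes from a Suzuki coupling of a 7-bromo lactam with a naphthyl boronate.
- The key C3–C4 bond comes from an intermolecular vinylogous Mannich addition of a laterally lithiated toluate to N-tert-butanesulfinyl acetaldimine, which sets C3; lactamisation follows.
- The toluate comes from orcinol, with the two oxygens told apart by chelation-controlled dealkylation; the naphthalene comes from a Stobbe (aldol-type) condensation and Friedel–Crafts closure.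
- Ring order: second naphthalene ring (step 2), lactam ring (step 17), reopened (step 20) and reclosed as the dihydroisoquinoline (step 21).

Assumption: the SMILES fixes only C3 (S); the biaryl axis is unspecified, so it is not controlled and any atropisomers are carried together.

**Route**

Step 1
Reactants: 1 2-bromo-5-methoxybenzaldehyde; 2 dimethyl succinate
Product: 4 (3E)-4-(2-bromo-5-methoxyphenyl)-3-(methoxycarbonyl)but-3-enoic acid, via paraconate lactone 3 (not isolated)
Conditions: NaOMe, MeOH, reflux; then aq. HCl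
Reagents that add atoms: none
Why: Stobbe condensation, in which the succinate enolate adds to the aldehyde (intermolecular aldol), the alkoxide lactonises to 3 and base-induced ring opening gives the E half-ester with the aryl ring cis to the CH2CO2H arm.

Step 2
Reactants: 4
Product: 6 methyl 8-bromo-4-hydroxy-5-methoxynaphthalene-2-carboxylate, via naphthyl acetate 5 (not isolated)
Conditions: Ac2O, NaOAc, 140 °C; evaporate; then K2CO3, MeOH, rt; aq. HCl
Reagents that add atoms: none
Why: intramolecular Friedel–Crafts acylation through the mixed anhydride can only close ortho to OMe because Br blocks the para position, and base-catalysed methanolysis then frees the naphthol from its acetate.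

Step 3
Reactants: 6
Product: 7 methyl 8-bromo-5-methoxy-4-(propan-2-yloxy)naphthalene-2-carboxylate
Conditions: 2-bromopropane, K2CO3, DMF, 60 °C
Reagents that add atoms: 2-bromopropane CC(C)Br
Why: Williamson etherification installs an isopropyl ether that survives hydride, organometallic, basic and TFA conditions and is later cleaved by BCl3 without loss of methyl ethers.

Step 4
Reactants: 7
Product: 8 [8-bromo-5-methoxy-4-(propan-2-yloxy)naphthalen-2-yl]methanol
Conditions: iBu2AlH, CH2Cl2, −78 → 0 °C; aq. KNaC4H4O6 (potassium sodium tartrate)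
Reagents that add atoms: none
Why: hydride reduction of the ester to the primary alcohol leaves the aryl bromide untouched at low temperature.

Step 5
Reactants: 8
Product: 9 1-bromo-7-(bromomethyl)-4-methoxy-5-(propan-2-yloxy)naphthalene
Conditions: CBr4, PPh3, CH2Cl2, 0 °C
Reagents that add atoms: carbon tetrabromide BrC(Br)(Br)Br
Why: Appel bromination converts the benzylic alcohol under neutral conditions that spare the ethers.

Step 6
Reactants: 9
Product: 10 1-bromo-4-methoxy-7-methyl-5-(propan-2-yloxy)naphthalene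
Conditions: LiBEt3H, THF, 0 °C
Reagents that add atoms: none
Why: SN2 hydride displacement reduces the benzylic bromide to methyl much faster than any reaction at the aryl bromide.

Step 7
Reactants: 10
Product: 11 2-[4-methoxy-7-methyl-5-(propan-2-yloxy)naphthalen-1-yl]-4,4,5,5-tetramethyl-1,3,2-dioxaborolane
Conditions: B2pin2, PdCl2(dppf) (3 mol%), KOAc, 1,4-dioxane, 90 °C
Reagents that add atoms: bis(pinacolato)diboron CC1(C)OB(OC1(C)C)B1OC(C)(C)C(C)(C)O1
Why: Miyaura borylation of a 1-bromonaphthalene is routine and the weak base KOAc prevents homocoupling.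

Step 8
Reactants: 12 orcinol (5-methylbenzene-1,3-diol)
Product: 13 1-methyl-3,5-bis(propan-2-yloxy)benzene
Conditions: 2-bromopropane (excess), K2CO3, DMF, 70 °C
Reagents that add atoms: 2-bromopropane CC(C)Br
Why: double Williamson etherification gives a symmetric diether, so the next two ring substitutions have no regiochemical ambiguity.

Step 9
Reactants: 13
Product: 15 2-bromo-5-methyl-1,3-bis(propan-2-yloxy)benzene, via aryllithium 14 (not isolated)
Conditions: n-BuLi, TMEDA, THF, 0 °C → rt; then BrCCl2CCl2Br, −78 °C → rt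
Reagents that add atoms: 1,2-dibromo-1,1,2,2-tetrachloroethane BrC(Cl)(Cl)C(Cl)(Cl)Br
Why: directed ortho-metalation occurs at the position flanked by both alkoxy groups and electrophilic bromination of 14 places Br exactly at the future biaryl carbon.

Step 10
Reactants: 15
Product: 17 3-bromo-6-methyl-2,4-bis(propan-2-yloxy)benzaldehyde, via iminium chloride 16 (not isolated)
Conditions: POCl3, DMF, 0 → 80 °C; then ice/H2O
Reagents that add atoms: N,N-dimethylformamide CN(C)C=O; water O
Why: Vilsmeier–Haack formylation can only attack the two equivalent free positions (ortho and para to the alkoxy groups), and the isopropyl ethers tolerate POCl3.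

Step 11
Reactants: 17
Product: 18 3-bromo-2-hydroxy-6-methyl-4-(propan-2-yloxy)benzaldehyde
Conditions: BCl3 (1.1 equiv), CH2Cl2, −78 → −20 °C; H2O
Reagents that add atoms: none
Why: chelation of boron between the aldehyde oxygen and the ortho ether oxygen makes that isopropyl ether cleave selectively (Lewis-acid dealkylation), leaving the para one in place.

Step 12
Reactants: 18
Product: 19 3-bromo-2-methoxy-6-methyl-4-(propan-2-yloxy)benzaldehyde
Conditions: MeI, K2CO3, DMF, 40 °C
Reagents that add atoms: iodomethane CI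
Why: Williamson O-methylation of the only free phenol fixes the future 8-OMe / 6-O-isopropyl pattern.

Step 13
Reactants: 19
Product: 20 3-bromo-2-methoxy-6-methyl-4-(propan-2-yloxy)benzoic acid
Conditions: NaClO2, NaH2PO4, 2-methyl-2-butene, t-BuOH/H2O, rt
Reagents that add atoms: sodium chlorite [Na+].[O-]Cl=O
Why: Pinnick oxidation converts hindered aryl aldehydes cleanly, with the alkene scavenger protecting the electron-rich ring from chlorination.

Step 14
Reactants: 20
Product: 21 methyl 3-bromo-2-methoxy-6-methyl-4-(propan-2-yloxy)benzoate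
Conditions: MeI, K2CO3, DMF, rt
Reagents that add atoms: iodomethane CI
Why: carboxylate O-alkylation (SN2) is used because the doubly ortho-substituted acid resists Fischer esterification.

Step 15
Reactants: 22 acetaldehyde; 23 2-methylpropane-2-sulfinamide
Product: 24 N-[(1E)-ethylidene]-2-methylpropane-2-sulfinamide
Conditions: CuSO4, CH2Cl2, 0 °C → rt (excess 22)
Reagents that add atoms: none
Why: Lewis-acid and dehydrating-agent promoted imine condensation gives the E sulfinyl aldimine without racemisation at sulfur.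

Step 16
Reactants: 21; 24
Product: 26 methyl 3-bromo-2-methoxy-6-{(2S)-2-[(2-methylpropane-2-sulfinyl)amino]propyl}-4-(propan-2-yloxy)benzoate, via lithiated toluate 25 (not isolated)
Conditions: LiN(iPr)2 (1.05 equiv), THF, −78 °C; then 24 (1.2 equiv), −78 °C; aq. NH4Cl
Reagents that add atoms: none
Why: vinylogous Mannich-type addition, in which the benzylic anion 25 (an extended ester enolate) attacks the Re face of the sulfinyl aldimine (its enantiomer chosen for that face) through a six-membered lithium-chelated chair with tert-butyl equatorial, setting C3 as S; the minor diastereomer is removed by chromatography.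

Step 17
Reactants: 26
Product: 28 (3S)-7-bromo-8-methoxy-3-methyl-6-(propan-2-yloxy)-3,4-dihydroisoquinolin-1(2H)-one, via amino ester hydrochloride 27 (not isolated)
Conditions: HCl (4 M in dioxane), MeOH, 0 °C → rt; evaporate; then K2CO3, MeOH, 60 °C
Reagents that add atoms: none
Why: acidic N–S cleavage frees the amine, which closes the six-membered lactam by intramolecular aminolysis of the ester without touching the stereocentre, so the lactam carbon (future C1) is ortho to the OMe by construction.

Step 18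
Reactants: 28; 11
Product: 29 (3S)-8-methoxy-7-[4-methoxy-7-methyl-5-(propan-2-yloxy)naphthalen-1-yl]-3-methyl-6-(propan-2-yloxy)-3,4-dihydroisoquinolin-1(2H)-one
Conditions: Pd(OAc)2 (5 mol%), SPhos (10 mol%), K3PO4, toluene/H2O, 100 °C
Reagents that add atoms: none
Why: Suzuki–Miyaura coupling with a bulky electron-rich biarylphosphine is suited to a di-ortho-alkoxy aryl bromide and a 1-naphthyl boronate, and the free lactam N–H is tolerated.

Step 19
Reactants: 29
Product: 30 tert-butyl (3S)-8-methoxy-7-[4-methoxy-7-methyl-5-(propan-2-yloxy)naphthalen-1-yl]-3-methyl-1-oxo-6-(propan-2-yloxy)-3,4-dihydroisoquinoline-2(1H)-carboxylate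
Conditions: Boc2O, DMAP, Et3N, MeCN, rt
Reagents that add atoms: di-tert-butyl dicarbonate CC(C)(C)OC(=O)OC(=O)OC(C)(C)C
Why: DMAP-catalysed N-acylation turns the lactam into an imide-like carbonyl that is electrophilic enough for a single Grignard addition.

Step 20
Reactants: 30
Product: 31 tert-butyl N-[(2S)-1-{2-acetyl-3-methoxy-4-[4-methoxy-7-methyl-5-(propan-2-yloxy)naphthalen-1-yl]-5-(propan-2-yloxy)phenyl}propan-2-yl]carbamate
Conditions: MeMgBr, THF, −78 → 0 °C; aq. NH4Cl
Reagents that add atoms: methylmagnesium bromide C[Mg]Br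
Why: Grignard addition to the N-Boc lactam carbonyl gives a magnesium hemiaminal that resists a second addition and opens to the keto carbamate on work-up (any ring tautomer converges in step 21).

Step 21
Reactants: 31
Product: 33 (3S)-8-methoxy-7-[4-methoxy-7-methyl-5-(propan-2-yloxy)naphthalen-1-yl]-1,3-dimethyl-6-(propan-2-yloxy)-3,4-dihydroisoquinoline, via amino ketone trifluoroacetate 32 (not isolated)
Conditions: TFA, CH2Cl2, 0 °C → rt; then aq. NaHCO3
Reagents that add atoms: none
Why: acidolytic Boc removal is followed by spontaneous intramolecular ketimine condensation to the six-membered C=N ring, while isopropyl ethers and C3 are unaffected; the ring is closed before BCl3 is used so no aryl ketone remains to direct cleavage of the ortho OMe.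

Step 22
Reactants: 33
Product: 34 (3S)-7-(5-hydroxy-4-methoxy-7-methylnaphthalen-1-yl)-8-methoxy-1,3-dimethyl-3,4-dihydroisoquinolin-6-ol
Conditions: BCl3 (6 equiv), CH2Cl2, −78 → 0 °C; H2O, then aq. NaHCO3
Reagents that add atoms: none
Why: Lewis-acid dealkylation removes secondary isopropyl ethers much faster than methyl ethers, and the imine nitrogen lone pair points away from the 8-OMe so no chelation-assisted demethylation is expected.

**Compound list**

1 | 2-bromo-5-methoxybenzaldehyde | COc1ccc(Br)c(C=O)c1 | starting material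
2 | dimethyl succinate | COC(=O)CCC(=O)OC | starting material
3 | methyl 2-(2-bromo-5-methoxyphenyl)-5-oxooxolane-3-carboxylate (paraconate lactone) | COC(=O)C1CC(=O)OC1c1cc(OC)ccc1Br | intermediate
4 | (3E)-4-(2-bromo-5-methoxyphenyl)-3-(methoxycarbonyl)but-3-enoic acid | COC(=O)/C(CC(=O)O)=C/c1cc(OC)ccc1Br | intermediate
5 | methyl 4-(acetyloxy)-8-bromo-5-methoxynaphthalene-2-carboxylate | COC(=O)c1cc(OC(C)=O)c2c(OC)ccc(Br)c2c1 | intermediate
6 | methyl 8-bromo-4-hydroxy-5-methoxynaphthalene-2-carboxylate | COC(=O)c1cc(O)c2c(OC)ccc(Br)c2c1 | intermediate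
7 | methyl 8-bromo-5-methoxy-4-(propan-2-yloxy)naphthalene-2-carboxylate | COC(=O)c1cc(OC(C)C)c2c(OC)ccc(Br)c2c1 | intermediate
8 | [8-bromo-5-methoxy-4-(propan-2-yloxy)naphthalen-2-yl]methanol | OCc1cc(OC(C)C)c2c(OC)ccc(Br)c2c1 | intermediate
9 | 1-bromo-7-(bromomethyl)-4-methoxy-5-(propan-2-yloxy)naphthalene | BrCc1cc(OC(C)C)c2c(OC)ccc(Br)c2c1 | intermediate
10 | 1-bromo-4-methoxy-7-methyl-5-(propan-2-yloxy)naphthalene | Cc1cc(OC(C)C)c2c(OC)ccc(Br)c2c1 | intermediate
11 | 2-[4-methoxy-7-methyl-5-(propan-2-yloxy)naphthalen-1-yl]-4,4,5,5-tetramethyl-1,3,2-dioxaborolane | Cc1cc(OC(C)C)c2c(OC)ccc(B3OC(C)(C)C(C)(C)O3)c2c1 | intermediate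
12 | orcinol (5-methylbenzene-1,3-diol) | Cc1cc(O)cc(O)c1 | starting material
13 | 1-methyl-3,5-bis(propan-2-yloxy)benzene | Cc1cc(OC(C)C)cc(OC(C)C)c1 | intermediate
14 | [4-methyl-2,6-bis(propan-2-yloxy)phenyl]lithium | [Li]c1c(OC(C)C)cc(C)cc1OC(C)C | intermediate
15 | 2-bromo-5-methyl-1,3-bis(propan-2-yloxy)benzene | Cc1cc(OC(C)C)c(Br)c(OC(C)C)c1 | intermediate
16 | N-{[3-bromo-6-methyl-2,4-bis(propan-2-yloxy)phenyl]methylidene}-N-methylmethanaminium chloride | C[N+](C)=Cc1c(C)cc(OC(C)C)c(Br)c1OC(C)C.[Cl-] | intermediate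
17 | 3-bromo-6-methyl-2,4-bis(propan-2-yloxy)benzaldehyde | Cc1cc(OC(C)C)c(Br)c(OC(C)C)c1C=O | intermediate
18 | 3-bromo-2-hydroxy-6-methyl-4-(propan-2-yloxy)benzaldehyde | Cc1cc(OC(C)C)c(Br)c(O)c1C=O | intermediate
19 | 3-bromo-2-methoxy-6-methyl-4-(propan-2-yloxy)benzaldehyde | Cc1cc(OC(C)C)c(Br)c(OC)c1C=O | intermediate
20 | 3-bromo-2-methoxy-6-methyl-4-(propan-2-yloxy)benzoic acid | Cc1cc(OC(C)C)c(Br)c(OC)c1C(=O)O | intermediate
21 | methyl 3-bromo-2-methoxy-6-methyl-4-(propan-2-yloxy)benzoate | COC(=O)c1c(C)cc(OC(C)C)c(Br)c1OC | intermediate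
22 | acetaldehyde | CC=O | starting material
23 | 2-methylpropane-2-sulfinamide (one enantiomer; sulfur drawn without its configuration here and in 24 and 26) | CC(C)(C)S(=O)N | starting material
24 | N-[(1E)-ethylidene]-2-methylpropane-2-sulfinamide | CC(C)(C)S(=O)/N=C/C | intermediate
25 | {[4-bromo-3-methoxy-2-(methoxycarbonyl)-5-(propan-2-yloxy)phenyl]methyl}lithium | [Li]Cc1cc(OC(C)C)c(Br)c(OC)c1C(=O)OC | intermediate
26 | methyl 3-bromo-2-methoxy-6-{(2S)-2-[(2-methylpropane-2-sulfinyl)amino]propyl}-4-(propan-2-yloxy)benzoate | COC(=O)c1c(C[C@H](C)NS(=O)C(C)(C)C)cc(OC(C)C)c(Br)c1OC | intermediate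
27 | methyl 6-[(2S)-2-aminopropyl]-3-bromo-2-methoxy-4-(propan-2-yloxy)benzoate hydrochloride | COC(=O)c1c(C[C@H](C)[NH3+])cc(OC(C)C)c(Br)c1OC.[Cl-] | intermediate
28 | (3S)-7-bromo-8-methoxy-3-methyl-6-(propan-2-yloxy)-3,4-dihydroisoquinolin-1(2H)-one | C[C@H]1Cc2cc(OC(C)C)c(Br)c(OC)c2C(=O)N1 | intermediate
29 | (3S)-8-methoxy-7-[4-methoxy-7-methyl-5-(propan-2-yloxy)naphthalen-1-yl]-3-methyl-6-(propan-2-yloxy)-3,4-dihydroisoquinolin-1(2H)-one | C[C@H]1Cc2cc(OC(C)C)c(-c3ccc(OC)c4c(OC(C)C)cc(C)cc34)c(OC)c2C(=O)N1 | intermediate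
30 | tert-butyl (3S)-8-methoxy-7-[4-methoxy-7-methyl-5-(propan-2-yloxy)naphthalen-1-yl]-3-methyl-1-oxo-6-(propan-2-yloxy)-3,4-dihydroisoquinoline-2(1H)-carboxylate | C[C@H]1Cc2cc(OC(C)C)c(-c3ccc(OC)c4c(OC(C)C)cc(C)cc34)c(OC)c2C(=O)N1C(=O)OC(C)(C)C | intermediate
31 | tert-butyl N-[(2S)-1-{2-acetyl-3-methoxy-4-[4-methoxy-7-methyl-5-(propan-2-yloxy)naphthalen-1-yl]-5-(propan-2-yloxy)phenyl}propan-2-yl]carbamate | CC(=O)c1c(C[C@H](C)NC(=O)OC(C)(C)C)cc(OC(C)C)c(-c2ccc(OC)c3c(OC(C)C)cc(C)cc23)c1OC | intermediate
32 | 1-{2-[(2S)-2-aminopropyl]-6-methoxy-5-[4-methoxy-7-methyl-5-(propan-2-yloxy)naphthalen-1-yl]-4-(propan-2-yloxy)phenyl}ethan-1-one trifluoroacetate | CC(=O)c1c(C[C@H](C)[NH3+])cc(OC(C)C)c(-c2ccc(OC)c3c(OC(C)C)cc(C)cc23)c1OC.[O-]C(=O)C(F)(F)F | intermediate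
33 | (3S)-8-methoxy-7-[4-methoxy-7-methyl-5-(propan-2-yloxy)naphthalen-1-yl]-1,3-dimethyl-6-(propan-2-yloxy)-3,4-dihydroisoquinoline | COc1c2c(cc(OC(C)C)c1-c1ccc(OC)c3c(OC(C)C)cc(C)cc13)C[C@H](C)N=C2C | intermediate
34 | (3S)-7-(5-hydroxy-4-methoxy-7-methylnaphthalen-1-yl)-8-methoxy-1,3-dimethyl-3,4-dihydroisoquinolin-6-ol | COc1c2c(cc(O)c1-c1ccc(OC)c3c(O)cc(C)cc13)C[C@H](C)N=C2C | target

**Totals and risks**

Total step count: 22. Longest linear sequence: 14 steps (from 12 through steps 8–14 and 16–22 to 34).

The three steps most likely to fail: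

Step 16 (lateral lithiation and Mannich addition). The enolisable aldimine 24 can be deprotonated instead of attacked, and the diastereoselectivity may be modest. The fallback sets out from 21: the benzylic anion (LiN(iPr)2, THF, −78 °C) is acylated with N-methoxy-N-methylacetamide in a Claisen-type acylation to give methyl 3-bromo-2-methoxy-6-(2-oxopropyl)-4-(propan-2-yloxy)benzoate F1. F1 is condensed with (S)-2-methylpropane-2-sulfinamide F5 (Ti(OEt)4, THF) to methyl 3-bromo-2-methoxy-6-[(2E)-2-{[(S)-2-methylpropane-2-sulfinyl]imino}propyl]-4-(propan-2-yloxy)benzoate F2. Reduction of F2 with NaBH4 at −48 °C delivers hydride through the cyclic sulfinyl-bound transition state to give the S amine F6, and the fallback comes back to the route at step 17, with F6 in place of 26.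

Step 18 (Suzuki coupling). The di-ortho-alkoxy bromide 28 is slow in oxidative addition and boronate 11 can protodeboronate. The fallback is a Negishi coupling that sets out from 10: bromine–lithium exchange (n-BuLi, THF, −78 °C) and transmetalation with ZnCl2 give chloro[4-methoxy-7-methyl-5-(propan-2-yloxy)naphthalen-1-yl]zinc F3. F3 is coupled with 28 using Pd2(dba)3/RuPhos in THF at 65 °C, and the fallback comes back to the route at 29.

Step 20 (Grignard opening of the N-Boc lactam). The carbonyl is hindered and electron-rich, so attack at the Boc carbonyl or incomplete reaction is possible. The fallback sets out from 29: O-activation with Tf2O and 2-fluoropyridine (CH2Cl2, −78 → 0 °C) gives (3S)-8-methoxy-7-[4-methoxy-7-methyl-5-(propan-2-yloxy)naphthalen-1-yl]-3-methyl-6-(propan-2-yloxy)-3,4-dihydroisoquinolin-1-yl trifluoromethanesulfonate F4. F4 is treated in the same flask with MeMgBr (addition–elimination at the imidoyl carbon), and the fallback comes back to the route at 33, bypassing 30 to 32.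

**Further compounds**

F1 | step 16 | methyl 3-bromo-2-methoxy-6-(2-oxopropyl)-4-(propan-2-yloxy)benzoate | COC(=O)c1c(CC(C)=O)cc(OC(C)C)c(Br)c1OC
F2 | step 16 | methyl 3-bromo-2-methoxy-6-[(2E)-2-{[(S)-2-methylpropane-2-sulfinyl]imino}propyl]-4-(propan-2-yloxy)benzoate | COC(=O)c1c(C/C(C)=N/[S@@](=O)C(C)(C)C)cc(OC(C)C)c(Br)c1OC
F3 | step 18 | chloro[4-methoxy-7-methyl-5-(propan-2-yloxy)naphthalen-1-yl]zinc | Cc1cc(OC(C)C)c2c(OC)ccc([Zn]Cl)c2c1
F4 | step 20 | (3S)-8-methoxy-7-[4-methoxy-7-methyl-5-(propan-2-yloxy)naphthalen-1-yl]-3-methyl-6-(propan-2-yloxy)-3,4-dihydroisoquinolin-1-yl trifluoromethanesulfonate | C[C@H]1Cc2cc(OC(C)C)c(-c3ccc(OC)c4c(OC(C)C)cc(C)cc34)c(OC)c2C(OS(=O)(=O)C(F)(F)F)=N1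
F5 | step 16 | (S)-2-methylpropane-2-sulfinamide | CC(C)(C)[S@](=O)N
F6 | step 16 | methyl 3-bromo-2-methoxy-6-[(2S)-2-{[(S)-2-methylpropane-2-sulfinyl]amino}propyl]-4-(propan-2-yloxy)benzoate | COC(=O)c1c(C[C@H](C)N[S@@](=O)C(C)(C)C)cc(OC(C)C)c(Br)c1OC
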